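Everything rests on disconnecting two neighbouring bonds of ring A, C4'–O and C5'–CHO, back to an aryne spanning C4'/C5' and N,N-dimethylformamide. One operation inserts the aryne into the formamide C=O bond, so the phenol and the aldehyde are installed simultaneously on an otherwise complete, hexasubstituted ring. The feature exploited is the adjacent C4'-OH/C5'-CHO pair of ring A together with the C6' oxygen beside C5', which steers the addition. The precursor is a fully substituted ortho-silylaryl triflate (SiMe3 on C5', OTf on C4') whose C6' oxygen and carboxyl group are both masked as benzyl groups; hydrogenolysis and depside esterification with ring B complete the synthesis.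

Key step: step 7

Remark: ring A is numbered C1' (bearing the depside carbonyl) to C6', so that C4', C5', C6' are C4, C3, C2 of the benzoate intermediates; ring B (C1 bears CO2Me) carries three C-methyl groups, so atraric acid needs one more methyl at C5.

Step 1
Reactants: 1 benzyl acetoacetate; 2 ethyl tiglate
Product: 4 benzyl 5,6-dimethyl-2,4-dioxocyclohexane-1-carboxylate (diastereomer mixture), via Michael adduct 3 (not isolated)
Conditions: KOtBu (1.1 equiv), t-BuOH, reflux; then aq. HCl
Reagents that add atoms: none
Why: Michael addition of the acetoacetate enolate to the β-carbon of the tiglate, then intramolecular Claisen (Dieckmann-type) condensation of the methyl ketone onto the ethyl ester, is the classical Michael–Claisen annulation to dihydroresorcylates; the three stereocentres are uncontrolled and disappear on aromatization.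

Step 2
Reactants: 4 benzyl 5,6-dimethyl-2,4-dioxocyclohexane-1-carboxylate
Product: 6 benzyl 3-bromo-2,4-dihydroxy-5,6-dimethylbenzoate, via bromine-free resorcylate 5 (not isolated)
Conditions: Br2 (2.05 equiv), NaOAc, AcOH, 15–25 °C
Reagents that add atoms: bromine BrBr
Why: Bromine-mediated aromatization of a dihydroresorcylate (C3 bromination, then loss of HBr through the enol) is followed in the same flask by electrophilic aromatic bromination at C3, the only unsubstituted ring carbon and activated by both hydroxyls; NaOAc buffers the HBr so that the benzyl ester is not cleaved.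

Step 3
Reactants: 6 benzyl 3-bromo-2,4-dihydroxy-5,6-dimethylbenzoate
Product: 7 benzyl 4-(allyloxy)-3-bromo-2-hydroxy-5,6-dimethylbenzoate
Conditions: allyl bromide (1.05 equiv), K2CO3, acetone, 40 °C
Reagents that add atoms: allyl bromide C=CCBr
Why: Williamson etherification is selective for the C4 hydroxyl because the C2 hydroxyl is held in a hydrogen bond to the ester carbonyl and is the less acidic and less nucleophilic of the two.

Step 4
Reactants: 7 benzyl 4-(allyloxy)-3-bromo-2-hydroxy-5,6-dimethylbenzoate
Product: 8 benzyl 4-(allyloxy)-2-(benzyloxy)-3-bromo-5,6-dimethylbenzoate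
Conditions: BnBr, K2CO3, KI (cat.), DMF, 60 °C
Reagents that add atoms: benzyl bromide BrCc1ccccc1
Why: Williamson etherification under more forcing conditions (dipolar solvent, heat, iodide catalysis) alkylates the remaining chelated phenol, the only nucleophilic site left.

Step 5
Reactants: 8 benzyl 4-(allyloxy)-2-(benzyloxy)-3-bromo-5,6-dimethylbenzoate
Product: 9 benzyl 2-(benzyloxy)-3-bromo-4-hydroxy-5,6-dimethylbenzoate
Conditions: Pd(PPh3)4 (3 mol%), morpholine, THF, rt
Reagents that add atoms: none
Why: Tsuji–Trost deallylation, in which zerovalent palladium ionizes the aryl allyl ether to a π-allyl complex that morpholine intercepts, while the benzyl ether, the benzyl ester and the crowded, electron-rich aryl bromide are inert at room temperature.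

Step 6
Reactants: 9 benzyl 2-(benzyloxy)-3-bromo-4-hydroxy-5,6-dimethylbenzoate
Product: 13 benzyl 2-(benzyloxy)-5,6-dimethyl-4-(trifluoromethylsulfonyloxy)-3-(trimethylsilyl)benzoate, via trimethylsilyl ether 10 (not isolated), via aryllithium 11 (not isolated), via lithium phenoxide 12 (not isolated)
Conditions: HMDS, THF, 70 °C, then evaporate; n-BuLi (1.05 equiv), THF, −100 °C; Tf2O, −100 °C → rt
Reagents that add atoms: hexamethyldisilazane C[Si](C)(C)N[Si](C)(C)C; trifluoromethanesulfonic anhydride O=S(=O)(OS(=O)(=O)C(F)(F)F)C(F)(F)F
Why: O-silylation, then bromine–lithium exchange (much faster at −100 °C than attack on the di-ortho-substituted benzyl ester), triggers the anionic 1,3 O→C silyl shift (retro-Brook rearrangement), and the phenoxide so released is trapped as its triflate, the standard one-pot passage from ortho-bromophenols to ortho-silylaryl triflates.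

Step 7
Reactants: 13 benzyl 2-(benzyloxy)-5,6-dimethyl-4-(trifluoromethylsulfonyloxy)-3-(trimethylsilyl)benzoate
Product: 17 benzyl 2-(benzyloxy)-3-formyl-4-hydroxy-5,6-dimethylbenzoate, via aryne 14 (not isolated), via aminobenzoxete 15 (not isolated), via quinone methide 16 (not isolated)
Conditions: CsF (3 equiv), anhydrous DMF (solvent, 0.05 M), rt; then H2O, rt
Reagents that add atoms: N,N-dimethylformamide CN(C)C=O; water O
Why: Desilylation by fluoride with 1,2-loss of triflate generates the C4'/C5' aryne 14; the carbonyl oxygen of the solvent DMF bonds to C4' and the carbanion thereby created at C5' collapses onto the iminium carbon, so the C4'–O and C5'–C bonds arise in one formal [2+2] insertion into the C=O bond. The closest known reaction type is the insertion of arynes, 3-alkoxyarynes included, into the C=O bond of formamides, which gives salicylaldehydes after hydrolysis. The only ring closed is the transient four-membered benzoxete 15 (4-exo-trig attack of the aryl anion on the iminium carbon); it reopens to the ortho-quinone methide 16, which water hydrolyses with loss of dimethylamine, so no ring of the product and no stereocentre is created. The selectivity at stake is the orientation of the addition: the σ-withdrawing C6' benzyloxy substituent polarizes and distorts the strained triple bond, so that the nucleophile enters at the remote carbon C4' and the negative charge develops at C5' next to oxygen, and this should outweigh the smaller steric counter-influence of the C3' methyl group. Capture of a second aryne by the product is suppressed by the large excess of DMF, by dilution and by adding water only once the precursor is consumed.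

Step 8
Reactants: 17 benzyl 2-(benzyloxy)-3-formyl-4-hydroxy-5,6-dimethylbenzoate
Product: 18 3-formyl-2,4-dihydroxy-5,6-dimethylbenzoic acid
Conditions: H2 (1 atm), 10% Pd/C, EtOAc, rt, stopped after two equivalents of H2; used without heating
Reagents that add atoms: none
Why: Catalytic hydrogenolysis cleaves the benzyl ester and the benzyl ether, whereas in a neutral aprotic solvent the chelated, doubly flanked aldehyde is reduced far more slowly, as expected for formyl-bearing depside building blocks.

Step 9
Reactants: 19 atraric acid (methyl 2,4-dihydroxy-3,6-dimethylbenzoate)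
Product: 20 methyl 5-formyl-2,4-dihydroxy-3,6-dimethylbenzoate
Conditions: Cl2CHOMe, TiCl4, CH2Cl2, 0 °C → rt; then aq. HCl
Reagents that add atoms: dichloromethyl methyl ether COC(Cl)Cl; water O
Why: Rieche formylation, in which the titanium-bound phenol directs the electrophile to C5, the only free ring position (ortho to the C4 hydroxyl and para to the C2 hydroxyl), and aqueous work-up releases the aldehyde.

Step 10
Reactants: 20 methyl 5-formyl-2,4-dihydroxy-3,6-dimethylbenzoate
Product: 21 methyl 2,4-dihydroxy-3,5,6-trimethylbenzoate
Conditions: Et3SiH (3 equiv), TFA, rt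
Reagents that add atoms: none
Why: Ionic hydrogenation, in which the protonated aldehyde gives a benzylic cation stabilized by the ortho and para hydroxyls and accepts hydride from the silane twice to leave a methyl group; the fully substituted ring excludes Friedel–Crafts side reactions.

Step 11
Reactants: 18 3-formyl-2,4-dihydroxy-5,6-dimethylbenzoic acid; 21 methyl 2,4-dihydroxy-3,5,6-trimethylbenzoate
Product: 23 pseudocyphellarin A, via mixed trifluoroacetic anhydride 22 (not isolated)
Conditions: TFAA, toluene, 0 °C → rt; then H2O
Reagents that add atoms: none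
Why: Trifluoroacetic anhydride turns the hindered salicylic acid into a mixed anhydride that acylates the C4 hydroxyl of ring B, its only phenol not tied up in a hydrogen bond, while the chelated C2 hydroxyl of ring B and both phenols of ring A stay passive, the established protecting-group-free way of joining hydroxy acids and phenols into depsides.

Compound list
1 | benzyl acetoacetate | CC(=O)CC(=O)OCc1ccccc1 | starting material
2 | ethyl tiglate, ethyl (E)-2-methylbut-2-enoate | C/C=C(\C)C(=O)OCC | starting material
3 | 1-benzyl 5-ethyl 2-acetyl-3,4-dimethylpentanedioate (Michael adduct, diastereomer mixture) | CCOC(=O)C(C)C(C)C(C(C)=O)C(=O)OCc1ccccc1 | intermediate (not isolated)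
4 | benzyl 5,6-dimethyl-2,4-dioxocyclohexane-1-carboxylate (diastereomer mixture, stereocentres not controlled) | O=C(OCc1ccccc1)C1C(=O)CC(=O)C(C)C1C | intermediate
5 | benzyl 2,4-dihydroxy-5,6-dimethylbenzoate | O=C(OCc1ccccc1)c1c(O)cc(O)c(C)c1C | intermediate (not isolated)
6 | benzyl 3-bromo-2,4-dihydroxy-5,6-dimethylbenzoate | O=C(OCc1ccccc1)c1c(O)c(Br)c(O)c(C)c1C | intermediate
7 | benzyl 4-(allyloxy)-3-bromo-2-hydroxy-5,6-dimethylbenzoate | O=C(OCc1ccccc1)c1c(O)c(Br)c(OCC=C)c(C)c1C | intermediate
8 | benzyl 4-(allyloxy)-2-(benzyloxy)-3-bromo-5,6-dimethylbenzoate | O=C(OCc1ccccc1)c1c(OCc2ccccc2)c(Br)c(OCC=C)c(C)c1C | intermediate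
9 | benzyl 2-(benzyloxy)-3-bromo-4-hydroxy-5,6-dimethylbenzoate | O=C(OCc1ccccc1)c1c(OCc2ccccc2)c(Br)c(O)c(C)c1C | intermediate
10 | benzyl 2-(benzyloxy)-3-bromo-5,6-dimethyl-4-(trimethylsilyloxy)benzoate | O=C(OCc1ccccc1)c1c(OCc2ccccc2)c(Br)c(O[Si](C)(C)C)c(C)c1C | intermediate (not isolated)
11 | aryllithium: benzyl 2-(benzyloxy)-3-lithio-5,6-dimethyl-4-(trimethylsilyloxy)benzoate | [Li]c1c(OCc2ccccc2)c(C(=O)OCc2ccccc2)c(C)c(C)c1O[Si](C)(C)C | intermediate (not isolated)
12 | lithium 3-(benzyloxy)-4-(benzyloxycarbonyl)-5,6-dimethyl-2-(trimethylsilyl)phenoxide | [Li+].[O-]c1c(C)c(C)c(C(=O)OCc2ccccc2)c(OCc2ccccc2)c1[Si](C)(C)C | intermediate (not isolated)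
13 | benzyl 2-(benzyloxy)-5,6-dimethyl-4-(trifluoromethylsulfonyloxy)-3-(trimethylsilyl)benzoate | O=C(OCc1ccccc1)c1c(C)c(C)c(OS(=O)(=O)C(F)(F)F)c([Si](C)(C)C)c1OCc1ccccc1 | intermediate
14 | aryne: benzyl 2-(benzyloxy)-5,6-dimethyl-3,4-didehydrobenzoate | O=C(OCc1ccccc1)C1=C(OCc2ccccc2)C#CC(C)=C1C | intermediate (not isolated)
15 | benzyl 3-(benzyloxy)-2-(dimethylamino)-5,6-dimethyl-2H-benzoxete-4-carboxylate (racemic at the aminal carbon) | CN(C)C1Oc2c(C)c(C)c(C(=O)OCc3ccccc3)c(OCc3ccccc3)c21 | intermediate (not isolated)
16 | ortho-quinone methide: benzyl 2-(benzyloxy)-3-[(dimethylamino)methylidene]-5,6-dimethyl-4-oxocyclohexa-1,5-diene-1-carboxylate (alkene geometry not defined) | O=C(OCc1ccccc1)C1=C(OCc2ccccc2)C(=CN(C)C)C(=O)C(C)=C1C | intermediate (not isolated)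
17 | benzyl 2-(benzyloxy)-3-formyl-4-hydroxy-5,6-dimethylbenzoate | O=C(OCc1ccccc1)c1c(C)c(C)c(O)c(C=O)c1OCc1ccccc1 | intermediate
18 | 3-formyl-2,4-dihydroxy-5,6-dimethylbenzoic acid | O=Cc1c(O)c(C)c(C)c(C(=O)O)c1O | intermediate
19 | atraric acid, methyl 2,4-dihydroxy-3,6-dimethylbenzoate | COC(=O)c1c(C)cc(O)c(C)c1O | starting material
20 | methyl 5-formyl-2,4-dihydroxy-3,6-dimethylbenzoate | COC(=O)c1c(C)c(C=O)c(O)c(C)c1O | intermediate
21 | methyl 2,4-dihydroxy-3,5,6-trimethylbenzoate | COC(=O)c1c(C)c(C)c(O)c(C)c1O | intermediate
22 | 3-formyl-2,4-dihydroxy-5,6-dimethylbenzoic trifluoroacetic anhydride | O=Cc1c(O)c(C)c(C)c(C(=O)OC(=O)C(F)(F)F)c1O | intermediate (not isolated)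
23 | pseudocyphellarin A, 3-hydroxy-4-(methoxycarbonyl)-2,5,6-trimethylphenyl 3-formyl-2,4-dihydroxy-5,6-dimethylbenzoate (no stereocentres) | COC(=O)c1c(C)c(C)c(OC(=O)c2c(C)c(C)c(O)c(C=O)c2O)c(C)c1O | target

Total step count: 11. Longest linear sequence: 9 steps (steps 1 to 8, then step 11); steps 9 and 10 form the ring B branch.

Steps most likely to fail

Step 7. DMF may add with the opposite orientation (oxygen at C5'), or the aryne may be consumed by the ortho-quinone methide or the phenoxide product before hydrolysis. The fallback leaves aryne chemistry and sets out from 8. Bromine–magnesium exchange with i-PrMgCl·LiCl (THF, 0 °C → rt), which tolerates the hindered ester, and quenching of the arylmagnesium with DMF should give benzyl 4-(allyloxy)-2-(benzyloxy)-3-formyl-5,6-dimethylbenzoate F1. Deallylation with Pd(PPh3)4 and sodium p-toluenesulfinate (THF/MeOH, rt), a scavenger that does not condense with the aldehyde, returns to the route at 17.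

Step 6. Butyllithium may attack the benzyl ester or a benzylic CH2 in competition with bromine–lithium exchange, or O-triflation of the crowded phenoxide may stay incomplete. The fallback avoids organolithium and the silyl migration and sets out from 8. Bromine–magnesium exchange with i-PrMgCl·LiCl and C-silylation of the arylmagnesium with TMSCl (THF, rt → 50 °C) should give benzyl 4-(allyloxy)-2-(benzyloxy)-5,6-dimethyl-3-(trimethylsilyl)benzoate F2. Deallylation with Pd(PPh3)4 and morpholine gives benzyl 2-(benzyloxy)-4-hydroxy-5,6-dimethyl-3-(trimethylsilyl)benzoate F3, and triflation (Tf2O, pyridine, CH2Cl2, 0 °C) rejoins the route at 13.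

Step 11. The mixed anhydride may acylate the phenols of ring A instead, or the doubly ortho-substituted phenol of ring B may attack too slowly. The fallback uses a preformed acid chloride with masked phenols, the classical depside approach, and sets out from 18. Acetylation (Ac2O, pyridine; aqueous work-up) gives 2,4-diacetoxy-3-formyl-5,6-dimethylbenzoic acid F4, and (COCl)2 with catalytic DMF in CH2Cl2 gives 2,4-diacetoxy-3-formyl-5,6-dimethylbenzoyl chloride F5. Acylation of 21 (pyridine, DMAP, CH2Cl2) gives the depside diacetate 3-hydroxy-4-(methoxycarbonyl)-2,5,6-trimethylphenyl 2,4-diacetoxy-3-formyl-5,6-dimethylbenzoate F6. Mild methanolysis (catalytic K2CO3, MeOH, 0 °C) should remove the two activated aryl acetates while the hindered depside ester survives, and arrives at 23.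

Further compounds
F1 | step 7 | benzyl 4-(allyloxy)-2-(benzyloxy)-3-formyl-5,6-dimethylbenzoate | O=C(OCc1ccccc1)c1c(OCc2ccccc2)c(C=O)c(OCC=C)c(C)c1C
F2 | step 6 | benzyl 4-(allyloxy)-2-(benzyloxy)-5,6-dimethyl-3-(trimethylsilyl)benzoate | O=C(OCc1ccccc1)c1c(OCc2ccccc2)c([Si](C)(C)C)c(OCC=C)c(C)c1C
F3 | step 6 | benzyl 2-(benzyloxy)-4-hydroxy-5,6-dimethyl-3-(trimethylsilyl)benzoate | O=C(OCc1ccccc1)c1c(OCc2ccccc2)c([Si](C)(C)C)c(O)c(C)c1C
F4 | step 11 | 2,4-diacetoxy-3-formyl-5,6-dimethylbenzoic acid | CC(=O)Oc1c(C=O)c(OC(C)=O)c(C)c(C)c1C(=O)O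
F5 | step 11 | 2,4-diacetoxy-3-formyl-5,6-dimethylbenzoyl chloride | CC(=O)Oc1c(C=O)c(OC(C)=O)c(C)c(C)c1C(=O)Cl
F6 | step 11 | 3-hydroxy-4-(methoxycarbonyl)-2,5,6-trimethylphenyl 2,4-diacetoxy-3-formyl-5,6-dimethylbenzoate | COC(=O)c1c(C)c(C)c(OC(=O)c2c(C)c(C)c(OC(C)=O)c(C=O)c2OC(C)=O)c(C)c1O
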